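**Retrosynthetic overview**
1. The last ring to close is ring G (O7″–C2). A silyl-triflate-triggered oxa-Michael addition in the aS rotamer of a 3-(flavan-8″-yl)flavone turns the flat chromone ring C into the (2S,3S) ketal by axial-to-central transfer; debenzylation follows.
2. Key disconnection: O1″–C8a″ of ring F together with C8″–C3. Both bonds are made in one pot from a fluoro alcohol and a 3-iodoflavone by an aryne relay (lithiation, LiF loss, alkoxide ring closure, zincation, Negishi coupling). The coupling gives both rotamers about C3–C8″, which are resolved by chromatography with thermal recycling before ring G is closed.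
3. Enabling feature: in ring D the ether carbon C8a″ and the carbon C8″ that carries C3 are neighbours, C8″ is flanked on its other side by the C7″ oxygen, and C4a″ carries the C4″–C3″–C2″ chain. This is the footprint of a C8″≡C8a″ aryne that the C2″ alkoxide can reach only at C8a″.
4. C2″ is set beforehand by CBS reduction of a dihydrochalcone-type ketone built from 5-fluororesorcinol (ring D) and 4′-benzyloxyacetophenone (ring E); its C–O bond is never broken afterwards.
5. Ring order: rings A, B, C arrive with apigenin and rings D, E with the building blocks; ring F forms in step 9 and ring G in step 11.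

Key step: step 9

Locants: chromanone unit O1, C2, C3, C4, C4a–C8a (ring A benzo, ring B the 4-hydroxyphenyl on C2, ring C the pyranone); flavan unit O1″, C2″–C4″, C4a″–C8a″ (ring D benzo, ring E the 4-hydroxyphenyl on C2″, ring F the pyran); ring G is the dihydrofuran O7″–C2–C3–C8″–C7″. The target is (2S,3S,2″R).

Assumption: the ketal of rings C and G is taken to be kinetically stable under neutral conditions but not necessarily the thermodynamic isomer (ring opening to a 3-aroyl-2-arylbenzofuran is possible in acid or base), so it is closed under kinetic control. The C3–C8″ axis of the 3-arylflavones is taken to be configurationally stable at room temperature and mobile above about 150 °C, so the two rotamers are separable diastereomers that can be re-equilibrated by heating. The aS rotamer would be identified by electronic circular dichroism or by correlation with the ketal it gives in step 11.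

**Route**

Step 1
Reactants: 1 5-fluororesorcinol (5-fluorobenzene-1,3-diol)
Product: 2 2-fluoro-4,6-dihydroxybenzaldehyde
Conditions: POCl3, DMF, MeCN, 0 °C to rt; then H2O, 50 °C
Reagents that add atoms: N,N-dimethylformamide CN(C)C=O; water O
Why: Vilsmeier–Haack formylation should go para to one hydroxyl and ortho to the other (as with resorcinol and orcinol), which is the position next to fluorine.

Step 2
Reactants: 2 2-fluoro-4,6-dihydroxybenzaldehyde
Product: 3 2-fluoro-6-hydroxy-4-(methoxymethoxy)benzaldehyde
Conditions: MOMCl (1.05 equiv), K2CO3, acetone, 0 °C to rt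
Reagents that add atoms: chloromethyl methyl ether COCCl
Why: Williamson etherification should take the 4-hydroxyl first, because it is para to the formyl group, more acidic and not hydrogen-bonded to the carbonyl.

Step 3
Reactants: 3 2-fluoro-6-hydroxy-4-(methoxymethoxy)benzaldehyde
Product: 4 2-(benzyloxy)-6-fluoro-4-(methoxymethoxy)benzaldehyde
Conditions: BnBr, K2CO3, DMF, 60 °C
Reagents that add atoms: benzyl bromide BrCc1ccccc1
Why: Williamson benzylation of the remaining chelated phenol under slightly more forcing conditions; the electron-rich ring keeps the fluoride inert to substitution.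

Step 4
Reactants: 4 2-(benzyloxy)-6-fluoro-4-(methoxymethoxy)benzaldehyde; 5 1-[4-(benzyloxy)phenyl]ethan-1-one
Product: 6 (2E)-3-[2-(benzyloxy)-6-fluoro-4-(methoxymethoxy)phenyl]-1-[4-(benzyloxy)phenyl]prop-2-en-1-one
Conditions: KOH (aq), EtOH/THF, rt
Reagents that add atoms: none
Why: Claisen–Schmidt aldol condensation of a non-enolizable aldehyde with an aryl methyl ketone should give the E-enone.

Step 5
Reactants: 6 the E-enone (2E)-3-[2-(benzyloxy)-6-fluoro-4-(methoxymethoxy)phenyl]-1-[4-(benzyloxy)phenyl]prop-2-en-1-one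
Product: 7 3-[2-(benzyloxy)-6-fluoro-4-(methoxymethoxy)phenyl]-1-[4-(benzyloxy)phenyl]propan-1-one
Conditions: H2 (1 atm), Pd/C, Ph2S (cat.), EtOAc, rt
Reagents that add atoms: none
Why: Chemoselective catalytic hydrogenation over sulfide-poisoned Pd/C should reduce the enone C=C and leave the benzyl ethers, the aryl fluoride and the aryl ketone.

Step 6
Reactants: 7 the saturated ketone 3-[2-(benzyloxy)-6-fluoro-4-(methoxymethoxy)phenyl]-1-[4-(benzyloxy)phenyl]propan-1-one
Product: 8 (1R)-3-[2-(benzyloxy)-6-fluoro-4-(methoxymethoxy)phenyl]-1-[4-(benzyloxy)phenyl]propan-1-ol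
Conditions: (S)-2-methyl-CBS-oxazaborolidine ((3aS)-1-methyl-3,3-diphenyltetrahydro-1H,3H-pyrrolo[1,2-c][1,3,2]oxazaborole, 0.2 equiv), BH3·SMe2, THF, −20 °C; then MeOH
Reagents that add atoms: none
Why: CBS reduction of an aryl alkyl ketone; with the aryl group as the large substituent the (S)-oxazaborolidine should deliver hydride to the Si face and set C2″ as R (the sense known for acetophenone).

Step 7
Reactants: 9 apigenin (5,7-dihydroxy-2-(4-hydroxyphenyl)-4H-chromen-4-one)
Product: 10 5,7-bis(benzyloxy)-2-[4-(benzyloxy)phenyl]-4H-chromen-4-one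
Conditions: BnBr (excess), K2CO3, DMF, 80 °C
Reagents that add atoms: benzyl bromide BrCc1ccccc1
Why: Exhaustive Williamson benzylation; heating and excess reagent are needed for the chelated 5-hydroxyl.

Step 8
Reactants: 10 tri-O-benzylapigenin (5,7-bis(benzyloxy)-2-[4-(benzyloxy)phenyl]-4H-chromen-4-one)
Product: 12 5,7-bis(benzyloxy)-2-[4-(benzyloxy)phenyl]-3-iodo-4H-chromen-4-one, via 3-lithioflavone 11 (not isolated)
Conditions: LiN(i-Pr)2 (LDA), THF, −78 °C; then I2, −78 °C to rt
Reagents that add atoms: iodine II
Why: Deprotonative metalation of a flavone at C3 (the only vinylic C–H next to the carbonyl) followed by iodine quench fixes the iodide regiospecifically at C3.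

Step 9
Reactants: 8 the (1R)-fluoro alcohol (1R)-3-[2-(benzyloxy)-6-fluoro-4-(methoxymethoxy)phenyl]-1-[4-(benzyloxy)phenyl]propan-1-ol; 12 the 3-iodoflavone 5,7-bis(benzyloxy)-2-[4-(benzyloxy)phenyl]-3-iodo-4H-chromen-4-one
Product: 17 5,7-bis(benzyloxy)-2-[4-(benzyloxy)phenyl]-3-{(2R)-5-(benzyloxy)-2-[4-(benzyloxy)phenyl]-7-(methoxymethoxy)-3,4-dihydro-2H-chromen-8-yl}-4H-chromen-4-one as both rotamers about the C3–C8″ axis, via dilithio species 13 (not isolated), via aryne alkoxide 14 (not isolated), via 8-lithioflavan 15 (not isolated), via arylzinc chloride 16 (not isolated)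
Conditions: n-BuLi (2.1 equiv), THF (dilute), −78 °C, then warm to −15 °C; ZnCl2, −15 °C to rt; then 12, Pd2(dba)3 (cat.), RuPhos, THF/NMP, 65 °C
Reagents that add atoms: none
Why: n-BuLi first forms the lithium alkoxide and then lithiates the only ring-D C–H that lies between fluorine and the OMOM group (C8″); on warming LiF is lost to give the C8″≡C8a″ aryne 14, the tethered alkoxide adds to C8a″, and the aryl anion left at C8″ is passed from lithium to zinc and cross-coupled with iodide 12 on zerovalent palladium (zincation prevents lithium–iodine exchange with 12). The closest known reaction type is the anionic aryne cyclization of tethered alkoxide or amide nucleophiles with capture of the resulting ortho-metalated arene by an electrophile, followed by a Negishi coupling. Ring F closes by 6-exo-dig attack of O1″ on the aryne carbon C8a″; no other ring is formed. C2″ keeps its R configuration because its C–O bond is never broken; the only new stereogenic element, the hindered C3–C8″ axis, is remote from C2″ and should form without bias, so 17 is expected as both rotamers (aS and aR, diastereomers), which are resolved in step 10. The step needs site-selective lithiation and regioselective aryne capture: only the anion ortho to fluorine can eliminate, the three-atom tether lets oxygen reach C8a″ only, and the C7″ OMOM group polarizes the aryne so that the carbanion develops at C8″ next to oxygen.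

Step 10
Reactants: 17 the MOM ether (both rotamers about C3–C8″)
Product: 18 5,7-bis(benzyloxy)-2-[4-(benzyloxy)phenyl]-3-{(2R)-5-(benzyloxy)-2-[4-(benzyloxy)phenyl]-7-hydroxy-3,4-dihydro-2H-chromen-8-yl}-4H-chromen-4-one as the aS atropisomer (P helicity about C3–C8″)
Conditions: chromatography on SiO2 at rt (aS rotamer of 17 collected; aR-enriched fraction of 17 heated in 1,2-dichlorobenzene, 160 °C, and chromatographed again); then aS rotamer, HCl (cat.), MeOH/THF, 35 °C
Reagents that add atoms: none
Why: The rotamers of 17 are diastereomers (fixed C2″ centre plus the hindered C3–C8″ axis) and should separate on silica, thermal rotation about the biaryl axis (atropisomerization) returns the aR-enriched fraction to the equilibrium mixture without touching C2″, and acid-catalysed acetal exchange with methanol (MOM ether methanolysis) then frees only the C7″ phenol at a temperature at which the axis does not turn and with acid too dilute to protonate the chromone.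

Step 11
Reactants: 18 the aS phenol
Product: 21 the penta-O-benzyl ether of the target (5,7,4′,5″,4‴-pentakis-benzyloxy; 2S,3S,2″R; rings C and G cis-fused), via silyloxyflavylium triflate 19 (not isolated), via silyl enol ether ketal 20 (not isolated)
Conditions: TBSOTf (1.05 equiv), CH2Cl2, −78 °C; 2,6-di-tert-butyl-4-methylpyridine, −78 to −30 °C; then AcOH/THF/H2O, 0 °C
Reagents that add atoms: none
Why: Proposed new method: silylation of the chromone carbonyl gives the 4-silyloxyflavylium ion 19, whose C2 is attacked by the C7″ hydroxyl that the aS axis holds over one face only (5-membered ring G, axial-to-central transfer, giving 2S; attack at C4 would only give a labile mixed silyl ketal that reverts); the hindered pyridine removes the proton to give the neutral silyl enol ether 20, which has no acid- or base-free path to the aromatic benzofuran isomer, and C-protonation during mild hydrolysis should give the cis ring fusion (3S) because a trans fusion of rings C and G is strained and C3 can equilibrate through the enol; the closest known reaction types are the silyl-triflate-promoted conjugate addition of silyl nucleophiles to chromones through 4-silyloxybenzopyrylium ions and the trapping of flavylium ions by phenols to give bicyclic ketals.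

Step 12
Reactants: 21 the penta-O-benzyl ketal
Product: 22 the target, (2S,3S)-5,7-dihydroxy-2-(4-hydroxyphenyl)chroman-4-one joined through C3–C8″ and C2–O–C7″ to (2″R)-5″-hydroxy-2″-(4-hydroxyphenyl)flavan
Conditions: H2 (1 atm), Pd(OH)2/C, THF/MeOH, rt
Reagents that add atoms: none
Why: Neutral hydrogenolysis of the five aryl benzyl ethers; bicyclic aryl ketals of this kind and the flavan C2″–O1″ bond are known to survive such debenzylation, and no stereocenter is touched.

**Compound list**
1 | 5-fluororesorcinol | Oc1cc(O)cc(F)c1 | starting material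
2 | 2-fluoro-4,6-dihydroxybenzaldehyde | O=Cc1c(F)cc(O)cc1O | intermediate
3 | 2-fluoro-6-hydroxy-4-(methoxymethoxy)benzaldehyde | O=Cc1c(F)cc(OCOC)cc1O | intermediate
4 | 2-(benzyloxy)-6-fluoro-4-(methoxymethoxy)benzaldehyde | O=Cc1c(F)cc(OCOC)cc1OCc1ccccc1 | intermediate
5 | 1-[4-(benzyloxy)phenyl]ethan-1-one | CC(=O)c1ccc(OCc2ccccc2)cc1 | starting material
6 | (2E)-3-[2-(benzyloxy)-6-fluoro-4-(methoxymethoxy)phenyl]-1-[4-(benzyloxy)phenyl]prop-2-en-1-one | O=C(/C=C/c1c(F)cc(OCOC)cc1OCc1ccccc1)c1ccc(OCc2ccccc2)cc1 | intermediate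
7 | 3-[2-(benzyloxy)-6-fluoro-4-(methoxymethoxy)phenyl]-1-[4-(benzyloxy)phenyl]propan-1-one | O=C(CCc1c(F)cc(OCOC)cc1OCc1ccccc1)c1ccc(OCc2ccccc2)cc1 | intermediate
8 | (1R)-3-[2-(benzyloxy)-6-fluoro-4-(methoxymethoxy)phenyl]-1-[4-(benzyloxy)phenyl]propan-1-ol | O[C@@H](c1ccc(OCc2ccccc2)cc1)CCc1c(F)cc(OCOC)cc1OCc1ccccc1 | intermediate
9 | apigenin | O=c1cc(-c2ccc(O)cc2)oc2cc(O)cc(O)c12 | starting material
10 | 5,7-bis(benzyloxy)-2-[4-(benzyloxy)phenyl]-4H-chromen-4-one | O=c1cc(-c2ccc(OCc3ccccc3)cc2)oc2cc(OCc3ccccc3)cc(OCc3ccccc3)c12 | intermediate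
11 | 3-lithio derivative of 10 | [Li]c1c(-c2ccc(OCc3ccccc3)cc2)oc2cc(OCc3ccccc3)cc(OCc3ccccc3)c2c1=O | intermediate
12 | 5,7-bis(benzyloxy)-2-[4-(benzyloxy)phenyl]-3-iodo-4H-chromen-4-one | O=c1c(I)c(-c2ccc(OCc3ccccc3)cc2)oc2cc(OCc3ccccc3)cc(OCc3ccccc3)c12 | intermediate
13 | dilithio species of 8 (lithium alkoxide, aryllithium between F and OMOM) | [Li]O[C@@H](c1ccc(OCc2ccccc2)cc1)CCc1c(F)c([Li])c(OCOC)cc1OCc1ccccc1 | intermediate
14 | aryne lithium alkoxide (C8″≡C8a″) | [Li]O[C@@H](c1ccc(OCc2ccccc2)cc1)CCC1=C(OCc2ccccc2)C=C(OCOC)C#C1 | intermediate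
15 | (2R)-5-(benzyloxy)-2-[4-(benzyloxy)phenyl]-8-lithio-7-(methoxymethoxy)chroman | [Li]c1c(OCOC)cc(OCc2ccccc2)c2c1O[C@@H](c1ccc(OCc3ccccc3)cc1)CC2 | intermediate
16 | the corresponding chroman-8-ylzinc chloride | Cl[Zn]c1c(OCOC)cc(OCc2ccccc2)c2c1O[C@@H](c1ccc(OCc3ccccc3)cc1)CC2 | intermediate
17 | protected 3-(flavan-8″-yl)flavone with 7″-OMOM, both rotamers about C3–C8″ (aS and aR; axis not encoded in SMILES) | O=c1c(-c2c(OCOC)cc(OCc3ccccc3)c3c2O[C@@H](c2ccc(OCc4ccccc4)cc2)CC3)c(-c2ccc(OCc3ccccc3)cc2)oc2cc(OCc3ccccc3)cc(OCc3ccccc3)c12 | intermediate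
18 | 7″-hydroxy compound from 17, aS atropisomer (axis not encoded in SMILES) | O=c1c(-c2c(O)cc(OCc3ccccc3)c3c2O[C@@H](c2ccc(OCc4ccccc4)cc2)CC3)c(-c2ccc(OCc3ccccc3)cc2)oc2cc(OCc3ccccc3)cc(OCc3ccccc3)c12 | intermediate
19 | 4-(tert-butyldimethylsilyloxy)flavylium triflate of 18 | CC(C)(C)[Si](C)(C)Oc1c(-c2c(O)cc(OCc3ccccc3)c3c2O[C@@H](c2ccc(OCc4ccccc4)cc2)CC3)c(-c2ccc(OCc3ccccc3)cc2)[o+]c2cc(OCc3ccccc3)cc(OCc3ccccc3)c12.[O-]S(=O)(=O)C(F)(F)F | intermediate
20 | silyl enol ether ketal (ring G closed, C3=C4, C4–OTBS; C2 arranged as in 21) | CC(C)(C)[Si](C)(C)OC1=C2c3c(O[C@]2(c2ccc(OCc4ccccc4)cc2)Oc2cc(OCc4ccccc4)cc(OCc4ccccc4)c12)cc(OCc2ccccc2)c2c3O[C@@H](c3ccc(OCc4ccccc4)cc3)CC2 | intermediate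
21 | penta-O-benzyl ether of the target (2S,3S,2″R) | O=C1c2c(OCc3ccccc3)cc(OCc3ccccc3)cc2O[C@@]2(c3ccc(OCc4ccccc4)cc3)Oc3cc(OCc4ccccc4)c4c(c3[C@@H]12)O[C@@H](c1ccc(OCc3ccccc3)cc1)CC4 | intermediate
22 | target (2S,3S,2″R) | O=C1c2c(O)cc(O)cc2O[C@@]2(c3ccc(O)cc3)Oc3cc(O)c4c(c3[C@@H]12)O[C@@H](c1ccc(O)cc1)CC4 | target

**Step count**
Total steps: 12. Longest linear sequence: 10 (steps 1–6 and 9–12).

**Steps most likely to fail**

1. Step 11 (proposed new method). What may go wrong: silyl transfer to the phenol instead of ring closure, or re-ionization of the ketal with drainage toward the aromatic 3-aroylbenzofuran isomer. Fallback with known chemistry, setting out from 18: the carbonyl group is reduced with LiAlH4 (THF, 0 °C) to the flav-2-en-4-ol F1. HBF4·OEt2 ionizes it to the 3-arylflavylium tetrafluoroborate F2. On neutralization (NaHCO3) the C7″ phenol adds to C2 from the face fixed by the axis, the classical flavylium-to-ketal reaction (addition of an oxygen nucleophile at C4 is reversible, so the C2 ketal should accumulate), to give the 2H-chromene ketal F3. Hydroboration–oxidation of the C3=C4 bond (BH3·THF; NaBO3) should place oxygen on the benzylic, less substituted carbon and give the C4 alcohol F4. Dess–Martin oxidation returns to the route at 21, with C3 settling in the cis fusion through the enol.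

2. Step 9 (key step). What may go wrong: lithiation between the two alkoxy groups instead of next to fluorine, hydride transfer from the carbinol C–H to the aryne, protonation of the aryl anion before zincation, or sluggish coupling of the doubly ortho-substituted arylzinc. Fallback, setting out from 8, without an organometallic relay: t-BuOK in DMSO (80 °C) displaces fluoride intramolecularly (directly or through the same aryne; both give one product after protonation) to give the 8″-unsubstituted flavan F5. NBS (CH2Cl2, −40 °C) brominates C8″, the position known to react first in 5,7-dialkoxyflavans, to give the bromide F6. Miyaura borylation (B2pin2, PdCl2(dppf), KOAc) gives the pinacol boronate F7. Suzuki–Miyaura coupling with 12 (Pd(OAc)2, SPhos, K3PO4) returns to the route at 17, again as both rotamers.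

3. Step 12. What may go wrong: ring opening of the ketal to the aromatic benzofuran isomer on an acidic catalyst surface, or hydrogenolysis of the benzylic C2″–O1″ or C2–O bonds during a slow fivefold debenzylation. Fallback, setting out from 18, with the order of events changed: the benzyl groups are removed at the robust flavone stage (H2, Pd(OH)2/C) to give the hexaphenol F8. N,O-Bis(trimethylsilyl)acetamide converts all six hydroxyls into the hexakis(trimethylsilyl) ether F9. Catalytic TMSOTf (CH2Cl2, −78 °C) should then effect the same ketalization, with the C7″ silyl ether as nucleophile and transfer of its silyl group to the C4 oxygen, giving the silyl enol ether ketal F10. A citrate-buffered aqueous work-up removes all trimethylsilyl groups and returns to the route at the target 22.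

**Further compounds**
F1 | step 11 | 4-hydroxy-4H-chromene (flav-2-en-4-ol) from 18, C4 unassigned | OC1c2c(OCc3ccccc3)cc(OCc3ccccc3)cc2OC(c2ccc(OCc3ccccc3)cc2)=C1c1c(O)cc(OCc2ccccc2)c2c1O[C@@H](c1ccc(OCc3ccccc3)cc1)CC2
F2 | step 11 | 3-arylflavylium tetrafluoroborate | c1(-c2ccc(OCc3ccccc3)cc2)[o+]c2cc(OCc3ccccc3)cc(OCc3ccccc3)c2cc1-c1c(O)cc(OCc2ccccc2)c2c1O[C@@H](c1ccc(OCc3ccccc3)cc1)CC2.F[B-](F)(F)F
F3 | step 11 | 2H-chromene ketal (ring G closed, C3=C4, C4–H) | C1=C2c3c(O[C@]2(c2ccc(OCc4ccccc4)cc2)Oc2cc(OCc4ccccc4)cc(OCc4ccccc4)c12)cc(OCc2ccccc2)c2c3O[C@@H](c3ccc(OCc4ccccc4)cc3)CC2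
F4 | step 11 | C4 alcohol of 21, C4 unassigned | OC1c2c(OCc3ccccc3)cc(OCc3ccccc3)cc2O[C@@]2(c3ccc(OCc4ccccc4)cc3)Oc3cc(OCc4ccccc4)c4c(c3[C@@H]12)O[C@@H](c1ccc(OCc3ccccc3)cc1)CC4
F5 | step 9 | (2R)-5-(benzyloxy)-2-[4-(benzyloxy)phenyl]-7-(methoxymethoxy)chroman | COCOc1cc(OCc2ccccc2)c2c(c1)O[C@@H](c1ccc(OCc3ccccc3)cc1)CC2
F6 | step 9 | 8-bromo derivative of F5 | COCOc1cc(OCc2ccccc2)c2c(c1Br)O[C@@H](c1ccc(OCc3ccccc3)cc1)CC2
F7 | step 9 | 8-(pinacolboryl) derivative of F5 | COCOc1cc(OCc2ccccc2)c2c(c1B1OC(C)(C)C(C)(C)O1)O[C@@H](c1ccc(OCc3ccccc3)cc1)CC2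
F8 | step 12 | fully debenzylated 3-(flavan-8″-yl)apigenin, aS atropisomer | O=c1c(-c2c(O)cc(O)c3c2O[C@@H](c2ccc(O)cc2)CC3)c(-c2ccc(O)cc2)oc2cc(O)cc(O)c12
F9 | step 12 | hexakis(trimethylsilyl) ether of F8 | O=c1c(-c2c(O[Si](C)(C)C)cc(O[Si](C)(C)C)c3c2O[C@@H](c2ccc(O[Si](C)(C)C)cc2)CC3)c(-c2ccc(O[Si](C)(C)C)cc2)oc2cc(O[Si](C)(C)C)cc(O[Si](C)(C)C)c12
F10 | step 12 | trimethylsilyl enol ether ketal with five aryl trimethylsilyl ethers | C[Si](C)(C)OC1=C2c3c(O[C@]2(c2ccc(O[Si](C)(C)C)cc2)Oc2cc(O[Si](C)(C)C)cc(O[Si](C)(C)C)c12)cc(O[Si](C)(C)C)c2c3O[C@@H](c3ccc(O[Si](C)(C)C)cc3)CC2
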